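The runs come from a simulation with constants of no real substance; noise was put on by code.

The constants of these flasks are not given, so the first question is which one the earlier runs let us read.

| setting | teal | red | green | dawn | spring |
|---|---|---|---|---|---|
| E | 24 mM | 36 mM | 48 mM | 48 mM | 48 mM |
| J | 192 mM | 192 mM | 290 mM | 192 mM | 192 mM |
| D | 24 mM | 24 mM | 24 mM | 24.0 mM | 24.0 mM |
| temperature | 20 °C | 38 °C | 20 °C | 25 °C | 50 °C |
| remark | run made earlier | run made earlier | run made earlier |  |  |
| time |  |  |  | 5.0 min | 5.0 min |

| run | time / min | L / % | E / % |
|---|---|---|---|
| teal | 1.33 | 2 | 83 |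
| teal | 2.50 | 5 | 74 |
| teal | 4.00 | 14 | 66 |
| teal | 5.00 | 15 | 61 |
| red | 0.200 | 0 | 100 |
| red | 0.500 | 2 | 94 |
| red | 1.00 | 5 | 87 |
| red | 2.50 | 20 | 74 |
| green | 0.417 | 0 | 98 |
| green | 1.00 | 0 | 92 |
| green | 2.00 | 2 | 84 |
| green | 5.00 | 12 | 68 |

(readings scatter by 1.5 percentage points)

- the flask that comes out highest in amount of L, in percent of the E charged, or "all alike" when all lie within 1.5 percentage points (dawn / spring / all alike)
- L at the end, in percent of the E charged, dawn
- L at the end, in percent of the E charged, spring

- given per volume of solution although it is solid: J
- at the start none of J is in solution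

What do the runs show? In each run E falls first while L trails behind it, and at the last teal reading 24.0% of the charge is neither E nor L.

What constant does that give? I take the transit time (the mean lifetime of an intermediate), which is the part on the way divided by the L arriving per minute, and teal's late readings put it at 6.00 min.

Does it follow the charge? The green run, with twice the E and more J at the same temperature, reads 6.00 min, which matches teal, so I treat it as a matter of temperature.

And warmth? The red run at 38 °C reads 0.600 min, far shorter than teal.

Where is that weak? Red's gap is 6.00% against a scatter of 1.5 percentage points on each reading, so the hot end of this reckoning rests on a thin difference.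

What does it give for the new flasks? Drawing ln of the transit time straight against inverse temperature, dawn has 3.08 min, and spring has a transit time, the same ratio of what is on the way to what arrives per minute, of 0.149 min.

With E lost steadily, the arrived share of the loss after 5.0 min is 50.6% in dawn and 97.0% in spring. Borrowing green's loss for dawn and red's pace of loss for spring, both rough, I reckon 16.2% of L in dawn and 50.4% in spring, which stands higher.

The forecast says 17% for dawn, above my figure, and 50% for spring, and it names spring as the highest, its rates there being said to “leave little intermediate”.

Spring gives 53.4% of L and dawn 19.7%, so spring comes out highest.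

    Z → L (k = 0.100 s⁻¹, Ea = 91.0 kJ mol⁻¹)
    J ⇌ G, rate k2*(cs2 - [G]) while solid is left; crystals form when [G] > cs2 (solubility = 5.60 mM, k = 0.0200 s⁻¹)
    E + G ⇌ Z, settled at all times (K = 41.0 M⁻¹, ΔH = −16.0 kJ mol⁻¹)
    G + D → X (k = 0.550 M⁻¹ s⁻¹, Ea = 67.0 kJ mol⁻¹)
    (constants at 50 °C)

With the path from G + D to X struck out, spring gives 57.1%, which is 3.7 points above the flask as it ran. Z is what was on the way, and spring's transit time of 0.149 min, multiplied by the mean arrival of L over 5.0 min, gives 1.59%, where Z stood at 1.69% at the end of spring. In the flask like spring but charged with 96 mM of D, L reached 45.2%, the same product gives 1.35%, and Z stood at 1.41% at the end.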